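A direct plan would annulate a C5 enal onto 3',4'-dihydroxyacetophenone A1 to give chromenyl ketone A2, add the prenyl group to reach A3, join A3 to a resorcinol aldehyde by aldol condensation, reduce the enone and then the ketone enantioselectively to (R)-carbinol A4, and close the chroman last by Mitsunobu inversion.
Its weakest steps would be:
- the chromene annulation on the unsymmetrical catechol A1, because nothing would force the enal to engage the 4-OH/C5 pair and not the 3-OH/C2 pair;
- the prenyl installation (O-allylation, Claisen shift, cross-metathesis), because three operations, the last a Ru carbene beside the chromene alkene, would be spent on one C5 unit;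
- the Mitsunobu closure of A4, because the carbinol is benzylic to a ring with a para oxygen, so ionisation would erode the only stereocentre in the last step, on the most precious material, while three free phenols compete.

**Plan of the new route**
- The retrosynthesis first cuts, in the B ring, the C2'–CH2 bond of the prenyl group and the pyran bonds C5'–C4''/O4'–C2''. Both lead back to C5 ethers on oxygen: a 1,1-dimethylallyl ether on O3' and a 1,1-dimethylpropargyl ether on O4'.
- It then removes the C4 oxygen (flavanone), opens O1–C2 (oxa-Michael) and cuts C2–C3 (aldol), arriving at 2',4'-dihydroxyacetophenone and an aldehyde made from 3,4-dihydroxybenzaldehyde.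
- The feature that makes the key step possible is the 3',4'-catechol of the B ring: O3' has only C2', and O4' only C5', as an unsubstituted ortho carbon, and both appendages are C5 units that [3,3] shifts can deliver from oxygen to carbon.
- The rings arise in the order chroman (step 5), then pyran (step 7, the last step).
- Regiochemistry is fixed by the acidity of the 4-OH of the aldehyde and by the single free ortho positions. The prenyl group and the pyran arrive in one operation and no protecting group is needed. C2 is selected by a chiral catalyst at the ketone stage and is never a reaction centre afterwards.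

Key step: step 7

Assumption: the (S,S)-TsDPEN–Ru hydride is taken to reduce the (2S)-flavanone faster (hydride anti to the 2-aryl group, 4S carbinol, the usual sense for aryl alkyl ketones); should a first run show the opposite preference, the (R,R)-catalyst would be used.

## Route

Step 1
Reactants: 1 3,4-dihydroxybenzaldehyde; 2 3-chloro-3-methylbut-1-yne
Product: 3 3-hydroxy-4-[(2-methylbut-3-yn-2-yl)oxy]benzaldehyde
Conditions: 2 (1.1 equiv), DBU (1.05 equiv), CuCl2·2H2O (0.5 mol%), MeCN, −5 to 0 °C, N2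
Reagents that add atoms: 3-chloro-3-methylbut-1-yne (2), C#CC(C)(C)Cl
Why: Copper-catalysed propargylic etherification of a phenoxide should occur at O4 alone, because one equivalent of base ionises only the 4-OH, which is para to the formyl group and much more acidic than the 3-OH.

Step 2
Reactants: 4 2-methylbut-3-en-2-ol; 5 di-tert-butyl dicarbonate
Product: 6 tert-butyl 2-methylbut-3-en-2-yl carbonate
Conditions: n-BuLi (1.05 equiv), THF, −78 °C; then 5, −78 to 0 °C; H2O
Reagents that add atoms: di-tert-butyl dicarbonate (5), CC(C)(C)OC(=O)OC(=O)OC(C)(C)C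
Why: Alkoxycarbonylation of the lithium tert-alkoxide with Boc2O gives the mixed carbonate that serves as the 1,1-dimethylallyl donor.

Step 3
Reactants: 3 3-hydroxy-4-[(2-methylbut-3-yn-2-yl)oxy]benzaldehyde; 6 tert-butyl 2-methylbut-3-en-2-yl carbonate
Product: 7 3-[(2-methylbut-3-en-2-yl)oxy]-4-[(2-methylbut-3-yn-2-yl)oxy]benzaldehyde
Conditions: 6 (1.5 equiv), Pd(PPh3)4 (3 mol%), THF, 0 °C to rt, Ar; stopped as soon as 3 is consumed
Reagents that add atoms: tert-butyl 2-methylbut-3-en-2-yl carbonate (6), C=CC(C)(C)OC(=O)OC(C)(C)C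
Why: In this Tsuji–Trost O-allylation, Pd(0) ionises the tertiary allyl carbonate (the tert-butoxide released with CO2 deprotonates the phenol) and the phenoxide should attack the more substituted terminus of the 1,1-dimethyl-π-allyl complex under kinetic control, giving the branched tert-allyl ether.

Step 4
Reactants: 7 3-[(2-methylbut-3-en-2-yl)oxy]-4-[(2-methylbut-3-yn-2-yl)oxy]benzaldehyde; 8 1-(2,4-dihydroxyphenyl)ethanone
Product: 9 (E)-1-(2,4-dihydroxyphenyl)-3-{3-[(2-methylbut-3-en-2-yl)oxy]-4-[(2-methylbut-3-yn-2-yl)oxy]phenyl}prop-2-en-1-one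
Conditions: KOH (50% aq., 10 equiv), EtOH, rt, 48 h, N2; then AcOH to pH 6 at 0 °C
Reagents that add atoms: 1-(2,4-dihydroxyphenyl)ethanone (8), CC(=O)c1ccc(O)cc1O
Why: Claisen–Schmidt (aldol) condensation of the methyl ketone enolate with the non-enolisable aldehyde and E1cB dehydration should give the E-enone; both tertiary ethers are inert to hydroxide, and the work-up stays near neutral because the tert-allyl ether is acid-labile.

Step 5
Reactants: 9 (E)-1-(2,4-dihydroxyphenyl)-3-{3-[(2-methylbut-3-en-2-yl)oxy]-4-[(2-methylbut-3-yn-2-yl)oxy]phenyl}prop-2-en-1-one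
Product: 10 rac-7-hydroxy-2-{3-[(2-methylbut-3-en-2-yl)oxy]-4-[(2-methylbut-3-yn-2-yl)oxy]phenyl}chroman-4-one
Conditions: NaOAc (5 equiv), EtOH/H2O 4:1, 65 °C, N2; unchanged 9 recycled
Reagents that add atoms: none
Why: Intramolecular oxa-Michael addition (6-endo-trig) of the 2'-phenol to the enone under weakly basic buffering closes the chroman ring; C2 is deliberately formed racemic because step 6 selects it, and the temperature stays below the onset of the Claisen shifts.

Step 6
Reactants: 10 rac-7-hydroxy-2-{3-[(2-methylbut-3-en-2-yl)oxy]-4-[(2-methylbut-3-yn-2-yl)oxy]phenyl}chroman-4-one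
Product: 13 (2S)-2-{3-[(2-methylbut-3-en-2-yl)oxy]-4-[(2-methylbut-3-yn-2-yl)oxy]phenyl}chroman-7-ol, via cis-flavan-4-ol 11 (not isolated), via para-quinone methide 12 (not isolated)
Conditions: RuCl[(S,S)-TsDPEN](p-cymene) (2 mol%), HCO2H (3 equiv), Et3N (6 equiv), EtOAc, 40 °C, run to about half conversion; chromatography; recovered ketone (enriched in the 2R enantiomer) returned to step 5
Reagents that add atoms: none
Why: Noyori–Ikariya asymmetric transfer hydrogenation run as a kinetic resolution with domino deoxygenation: the catalyst should reduce the (2S)-ketone fast to the cis-(2S,4S)-carbinol 11, whose 7-OH (para to C4a) expels the C4 hydroxyl to give para-quinone methide 12, which takes up a second hydride at C4, so C2 is set by catalyst-controlled selection of one enantiomer, the slow ketone is re-racemised through the chalcone under the step 5 conditions, and the amine-rich medium spares the tert-allyl ether, the vinyl group and the alkyne.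

Step 7
Reactants: 13 (2S)-2-{3-[(2-methylbut-3-en-2-yl)oxy]-4-[(2-methylbut-3-yn-2-yl)oxy]phenyl}chroman-7-ol
Product: 17 Kazinol B (2S)-2-[8-hydroxy-2,2-dimethyl-7-(3-methylbut-2-en-1-yl)-2H-chromen-6-yl]chroman-7-ol, via prenylphenol 14 (not isolated), via allenylphenol 15 (not isolated), via ortho-quinone methide 16 (not isolated)
Conditions: o-xylene/N,N-diethylaniline 5:1 (0.02 M), Ar, base-washed sealed tube, 110 °C (2 h), then 145 °C (12 h)
Reagents that add atoms: none
Why: Heating should set off two sigmatropic sequences on the catechol ring: first the aromatic Claisen [3,3] shift of the 3'-O-(1,1-dimethylallyl) ether to C2', which inverts the allyl unit into the prenyl group and frees the 3'-OH after tautomerisation (14); then, at the higher temperature, the propargyl Claisen [3,3] shift of the 4'-O-(1,1-dimethylpropargyl) ether to C5', giving allenylphenol 15, whose [1,5]-H shift gives ortho-quinone methide 16. The pyran ring closes by thermal oxa-6π electrocyclisation of 16 (O4' onto the CMe2 terminus, disrotatory, six-membered); the closest known reaction types are the thermal chromene synthesis from aryl 1,1-dimethylpropargyl ethers and the Claisen rearrangement of aryl 1,1-dimethylallyl ethers to ortho-prenylphenols. No stereocentre is formed, and C2 should stay untouched because no bond to it is made or broken under neutral thermal conditions. The selectivity needed is regiochemical and the substrate secures it: each ether oxygen has only one unsubstituted ortho carbon (O3' to C2', O4' to C5'), the other ortho position being the neighbouring oxygen-bearing carbon. The amine cosolvent and base-washed glass are there to suppress acid-catalysed loss of the tert-allyl group and chroman formation from the new ortho-prenylphenol.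

## Compound list

1 | 3,4-dihydroxybenzaldehyde | O=Cc1ccc(O)c(O)c1 | starting material
2 | 3-chloro-3-methylbut-1-yne | C#CC(C)(C)Cl | starting material
3 | 3-hydroxy-4-[(2-methylbut-3-yn-2-yl)oxy]benzaldehyde | O=Cc1ccc(OC(C)(C)C#C)c(O)c1 | intermediate
4 | 2-methylbut-3-en-2-ol | C=CC(C)(C)O | starting material
5 | di-tert-butyl dicarbonate | CC(C)(C)OC(=O)OC(=O)OC(C)(C)C | starting material
6 | tert-butyl 2-methylbut-3-en-2-yl carbonate | C=CC(C)(C)OC(=O)OC(C)(C)C | intermediate
7 | 3-[(2-methylbut-3-en-2-yl)oxy]-4-[(2-methylbut-3-yn-2-yl)oxy]benzaldehyde | O=Cc1ccc(OC(C)(C)C#C)c(OC(C)(C)C=C)c1 | intermediate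
8 | 1-(2,4-dihydroxyphenyl)ethanone | CC(=O)c1ccc(O)cc1O | starting material
9 | (E)-1-(2,4-dihydroxyphenyl)-3-{3-[(2-methylbut-3-en-2-yl)oxy]-4-[(2-methylbut-3-yn-2-yl)oxy]phenyl}prop-2-en-1-one | O=C(/C=C/c1ccc(OC(C)(C)C#C)c(OC(C)(C)C=C)c1)c1ccc(O)cc1O | intermediate
10 | rac-7-hydroxy-2-{3-[(2-methylbut-3-en-2-yl)oxy]-4-[(2-methylbut-3-yn-2-yl)oxy]phenyl}chroman-4-one (racemic) | C=CC(C)(C)Oc1cc(C2CC(=O)c3ccc(O)cc3O2)ccc1OC(C)(C)C#C | intermediate
11 | (2S,4S)-2-{3-[(2-methylbut-3-en-2-yl)oxy]-4-[(2-methylbut-3-yn-2-yl)oxy]phenyl}chromane-4,7-diol (cis) | C=CC(C)(C)Oc1cc([C@@H]2C[C@H](O)c3ccc(O)cc3O2)ccc1OC(C)(C)C#C | intermediate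
12 | (2S)-2-{3-[(2-methylbut-3-en-2-yl)oxy]-4-[(2-methylbut-3-yn-2-yl)oxy]phenyl}-2,3-dihydro-7H-chromen-7-one (para-quinone methide) | C=CC(C)(C)Oc1cc([C@@H]2CC=C3C=CC(=O)C=C3O2)ccc1OC(C)(C)C#C | intermediate
13 | (2S)-2-{3-[(2-methylbut-3-en-2-yl)oxy]-4-[(2-methylbut-3-yn-2-yl)oxy]phenyl}chroman-7-ol | C=CC(C)(C)Oc1cc([C@@H]2CCc3ccc(O)cc3O2)ccc1OC(C)(C)C#C | intermediate
14 | (2S)-2-{3-hydroxy-2-(3-methylbut-2-en-1-yl)-4-[(2-methylbut-3-yn-2-yl)oxy]phenyl}chroman-7-ol | CC(C)=CCc1c([C@@H]2CCc3ccc(O)cc3O2)ccc(OC(C)(C)C#C)c1O | intermediate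
15 | (2S)-2-[3,4-dihydroxy-5-(3-methylbuta-1,2-dien-1-yl)-2-(3-methylbut-2-en-1-yl)phenyl]chroman-7-ol | CC(C)=CCc1c([C@@H]2CCc3ccc(O)cc3O2)cc(C=C=C(C)C)c(O)c1O | intermediate
16 | 2-hydroxy-4-[(2S)-7-hydroxychroman-2-yl]-3-(3-methylbut-2-en-1-yl)-6-(3-methylbut-2-en-1-ylidene)cyclohexa-2,4-dien-1-one (ortho-quinone methide) | CC(C)=CCC1=C(O)C(=O)C(=CC=C(C)C)C=C1[C@@H]2CCc3ccc(O)cc3O2 | intermediate
17 | Kazinol B, (2S)-2-[8-hydroxy-2,2-dimethyl-7-(3-methylbut-2-en-1-yl)-2H-chromen-6-yl]chroman-7-ol | CC(C)=CCc1c([C@@H]2CCc3ccc(O)cc3O2)cc2c(c1O)OC(C)(C)C=C2 | target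

## Totals and risks

Total steps: 7. Longest linear sequence: 6 (steps 1, 3, 4, 5, 6, 7).

**Step 7 (tandem Claisen cascade).** The tert-allyl ether may fragment (loss of the C5 unit) or migrate to the para position instead of into the crowded C2' site, and the new ortho-prenylphenol may close to a chroman under adventitious acid.
Fallback, setting out from 7 and coming back to the route at 14: the prenyl shift would be taken off the flavan and done on the small aldehyde, where the receiving carbon is flanked only by the formyl group. Heating 7 alone at about 110 °C (toluene, N,N-diethylaniline) would give, by aromatic Claisen rearrangement, 3-hydroxy-2-(3-methylbut-2-en-1-yl)-4-[(2-methylbut-3-yn-2-yl)oxy]benzaldehyde F1. Claisen–Schmidt condensation of F1 with 8 would give (E)-1-(2,4-dihydroxyphenyl)-3-{3-hydroxy-2-(3-methylbut-2-en-1-yl)-4-[(2-methylbut-3-yn-2-yl)oxy]phenyl}prop-2-en-1-one F2. Buffered oxa-Michael cyclisation would give rac-7-hydroxy-2-{3-hydroxy-2-(3-methylbut-2-en-1-yl)-4-[(2-methylbut-3-yn-2-yl)oxy]phenyl}chroman-4-one F3. The transfer hydrogenation of step 6 would then pass through (2S,4S)-2-{3-hydroxy-2-(3-methylbut-2-en-1-yl)-4-[(2-methylbut-3-yn-2-yl)oxy]phenyl}chromane-4,7-diol F4 and (2S)-2-{3-hydroxy-2-(3-methylbut-2-en-1-yl)-4-[(2-methylbut-3-yn-2-yl)oxy]phenyl}-2,3-dihydro-7H-chromen-7-one F5 to 14, now isolated. 14 would need only the propargyl Claisen/electrocyclisation (xylene, 140 °C) to reach 17 through 15 and 16.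

**Step 6 (resolving transfer hydrogenation/deoxygenation).** The rate difference between the two flavanone enantiomers may be too small, the terminal alkyne may slow the catalyst, and half of the material per pass is held back by design.
Fallback, setting out from 10 and coming back to the route at 11: the phenol would be masked so that a dynamic resolution of a non-phenolic flavanone can be used. Acylation of 10 (PivCl, Et3N, DMAP, CH2Cl2) would give rac-2-{3-[(2-methylbut-3-en-2-yl)oxy]-4-[(2-methylbut-3-yn-2-yl)oxy]phenyl}-4-oxochroman-7-yl pivalate F6. Ru–(S,S)-TsDPEN transfer hydrogenation with HCO2H and excess DBU in MeCN at 40 °C racemises C2 by base-induced retro-oxa-Michael/oxa-Michael equilibration. It should therefore funnel both enantiomers into (2S,4S)-4-hydroxy-2-{3-[(2-methylbut-3-en-2-yl)oxy]-4-[(2-methylbut-3-yn-2-yl)oxy]phenyl}chroman-7-yl pivalate F7. Methanolysis (K2CO3, MeOH) would give 11, which would be deoxygenated to 13 through 12 under the formate/amine conditions of step 6.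

**Step 3 (Pd-catalysed tert-allylation).** O-allylation of the crowded phenol may be slow, and Pd may isomerise the branched ether to the linear prenyl ether.
Fallback, setting out from 1 and coming back to the route at 7: the order of ether formation would be inverted and the tert-allyl ether made by semi-hydrogenation. Selective 4-O-protection of 1 (MOMCl, K2CO3, acetone) would give 3-hydroxy-4-(methoxymethoxy)benzaldehyde F8. Copper-catalysed propargylation with 2 (as in step 1) would give 4-(methoxymethoxy)-3-[(2-methylbut-3-yn-2-yl)oxy]benzaldehyde F9. HCl/MeOH would give 4-hydroxy-3-[(2-methylbut-3-yn-2-yl)oxy]benzaldehyde F10. Lindlar semi-hydrogenation (H2, Pd/CaCO3–Pb, quinoline, EtOAc) would give 4-hydroxy-3-[(2-methylbut-3-en-2-yl)oxy]benzaldehyde F11. A second copper-catalysed propargylation with 2 at the 4-OH would give 7.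

Further compounds
F1 | step 7 | 3-hydroxy-2-(3-methylbut-2-en-1-yl)-4-[(2-methylbut-3-yn-2-yl)oxy]benzaldehyde | O=Cc1ccc(OC(C)(C)C#C)c(O)c1CC=C(C)C
F2 | step 7 | (E)-1-(2,4-dihydroxyphenyl)-3-{3-hydroxy-2-(3-methylbut-2-en-1-yl)-4-[(2-methylbut-3-yn-2-yl)oxy]phenyl}prop-2-en-1-one | O=C(/C=C/c1ccc(OC(C)(C)C#C)c(O)c1CC=C(C)C)c1ccc(O)cc1O
F3 | step 7 | rac-7-hydroxy-2-{3-hydroxy-2-(3-methylbut-2-en-1-yl)-4-[(2-methylbut-3-yn-2-yl)oxy]phenyl}chroman-4-one | O=C1CC(c2ccc(OC(C)(C)C#C)c(O)c2CC=C(C)C)Oc2cc(O)ccc21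
F4 | step 7 | (2S,4S)-2-{3-hydroxy-2-(3-methylbut-2-en-1-yl)-4-[(2-methylbut-3-yn-2-yl)oxy]phenyl}chromane-4,7-diol | CC(C)=CCc1c([C@@H]2C[C@H](O)c3ccc(O)cc3O2)ccc(OC(C)(C)C#C)c1O
F5 | step 7 | (2S)-2-{3-hydroxy-2-(3-methylbut-2-en-1-yl)-4-[(2-methylbut-3-yn-2-yl)oxy]phenyl}-2,3-dihydro-7H-chromen-7-one | CC(C)=CCc1c([C@@H]2CC=C3C=CC(=O)C=C3O2)ccc(OC(C)(C)C#C)c1O
F6 | step 6 | rac-2-{3-[(2-methylbut-3-en-2-yl)oxy]-4-[(2-methylbut-3-yn-2-yl)oxy]phenyl}-4-oxochroman-7-yl pivalate | CC(C)(C)C(=O)Oc1ccc2C(=O)CC(c3ccc(OC(C)(C)C#C)c(OC(C)(C)C=C)c3)Oc2c1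
F7 | step 6 | (2S,4S)-4-hydroxy-2-{3-[(2-methylbut-3-en-2-yl)oxy]-4-[(2-methylbut-3-yn-2-yl)oxy]phenyl}chroman-7-yl pivalate | CC(C)(C)C(=O)Oc1ccc2[C@@H](O)C[C@@H](c3ccc(OC(C)(C)C#C)c(OC(C)(C)C=C)c3)Oc2c1
F8 | step 3 | 3-hydroxy-4-(methoxymethoxy)benzaldehyde | O=Cc1ccc(OCOC)c(O)c1
F9 | step 3 | 4-(methoxymethoxy)-3-[(2-methylbut-3-yn-2-yl)oxy]benzaldehyde | O=Cc1ccc(OCOC)c(OC(C)(C)C#C)c1
F10 | step 3 | 4-hydroxy-3-[(2-methylbut-3-yn-2-yl)oxy]benzaldehyde | O=Cc1ccc(O)c(OC(C)(C)C#C)c1
F11 | step 3 | 4-hydroxy-3-[(2-methylbut-3-en-2-yl)oxy]benzaldehyde | O=Cc1ccc(O)c(OC(C)(C)C=C)c1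
A1 | direct plan | 1-(3,4-dihydroxyphenyl)ethanone | CC(=O)c1ccc(O)c(O)c1
A2 | direct plan | 1-(8-hydroxy-2,2-dimethyl-2H-chromen-6-yl)ethanone | CC(=O)c1cc2C=CC(C)(C)Oc2c(O)c1
A3 | direct plan | 1-[8-hydroxy-2,2-dimethyl-7-(3-methylbut-2-en-1-yl)-2H-chromen-6-yl]ethanone | CC(=O)c1cc2C=CC(C)(C)Oc2c(O)c1CC=C(C)C
A4 | direct plan | (R)-3-(2,4-dihydroxyphenyl)-1-[8-hydroxy-2,2-dimethyl-7-(3-methylbut-2-en-1-yl)-2H-chromen-6-yl]propan-1-ol | O[C@H](CCc1ccc(O)cc1O)c1cc2C=CC(C)(C)Oc2c(O)c1CC=C(C)C
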